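**Retrosynthetic overview**

1. Target 29 comes from bromocyclohexene carbonate 25 by debromination, desilylation, benzoylation of O7 and hydrolysis of the carbonate (steps 15–18).
2. The strategy rests on two features: the cyclohexene ring C1–C6 is the one-carbon homologue of a cyclopentene C1=C5 that carries C7 on C1, and O1 and O2 are cis, so an acyl group on O2 can deliver the oxygen to C1.
3. Key disconnection: 25 ⇐ 6,6-dibromobicyclo[3.1.0]hexane 22, by insertion of C6 through electrocyclic opening of the C1–C5 bond and formation of the O1–C1 bond by the O2 tert-butyl carbonate; 22 ⇐ cyclopentene 20 + CBr2.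
4. Cyclopentene 20 ⇐ ring-closing metathesis of 1,6-diene 11 ⇐ two methylenations (lactol carbon, then C5 ketone) of a D-glucose thioglycoside whose oxygens are already told apart (O2 silyl, O3 PMB then benzoate, O4/O6 benzylidene then Boc and silyl).
5. Ring order: cyclopentene (step 7), cyclopropane (step 13), then cyclohexene and five-membered carbonate together (step 14).

Key step: step 14

Assumption: phenyl 4,6-O-benzylidene-1-thio-β-D-glucopyranoside, a catalogue derivative of D-glucose, is taken as the commercial entry; atoms are numbered as in the target (C7 = CH2O carbon), so glucose C1–C6 become C5, C4, C3, C2, C1 and C7, and C6 comes from the carbene.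

**Route**

Step 1
Reactants: 1 phenyl 4,6-O-benzylidene-1-thio-β-D-glucopyranoside; 2 4-methoxybenzyl chloride
Product: 4 phenyl 4,6-O-benzylidene-3-O-(4-methoxybenzyl)-1-thio-β-D-glucopyranoside, via 2,3-O-dibutylstannylene acetal 3 (not isolated)
Conditions: Bu2SnO, toluene, reflux (Dean–Stark); then PMBCl, CsF, DMF, 25 °C
Reagents that add atoms: 4-methoxybenzyl chloride, COc1ccc(CCl)cc1; dibutyltin oxide, CCCC[Sn](=O)CCCC (its tin stays only in 3)
Why: Tin-acetal activation of the trans-diequatorial 2,3-diol followed by fluoride-promoted alkylation is expected to favour O3 in 4,6-O-benzylidene β-thioglucosides (any 2-O-isomer is removed by chromatography), which puts the removable ether on the oxygen that later carries the benzoate; no stereocentre is touched.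

Step 2
Reactants: 4 phenyl 4,6-O-benzylidene-3-O-(4-methoxybenzyl)-1-thio-β-D-glucopyranoside; 5 triisopropylsilyl trifluoromethanesulfonate
Product: 6 phenyl 4,6-O-benzylidene-3-O-(4-methoxybenzyl)-2-O-triisopropylsilyl-1-thio-β-D-glucopyranoside
Conditions: TIPSOTf, 2,6-lutidine, CH2Cl2, 0 → 25 °C
Reagents that add atoms: triisopropylsilyl trifluoromethanesulfonate, CC(C)[Si](OS(=O)(=O)C(F)(F)F)(C(C)C)C(C)C
Why: Silyl triflate silylation of the remaining hindered 2-OH; the triisopropylsilyl group is chosen because it does not migrate under the later basic olefinations, resists acid, and cannot take part in the key step.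

Step 3
Reactants: 6 phenyl 4,6-O-benzylidene-3-O-(4-methoxybenzyl)-2-O-triisopropylsilyl-1-thio-β-D-glucopyranoside
Product: 7 4,6-O-benzylidene-3-O-(4-methoxybenzyl)-2-O-triisopropylsilyl-D-glucopyranose (anomer mixture)
Conditions: NBS, acetone/H2O (9:1), −15 → 0 °C
Reagents that add atoms: water, O
Why: Oxidative hydrolysis of a thioglycoside (bromosulfonium ion, loss of PhSBr, capture of the oxocarbenium ion by water) should free the hemiacetal without touching the acetal, PMB ether or silyl ether.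

Step 4
Reactants: 7 4,6-O-benzylidene-3-O-(4-methoxybenzyl)-2-O-triisopropylsilyl-D-glucopyranose; 8 methyltriphenylphosphonium bromide
Product: 9 5,7-O-benzylidene-1,2-dideoxy-4-O-(4-methoxybenzyl)-3-O-triisopropylsilyl-D-gluco-hept-1-enitol (free 6-OH on the dioxane ring)
Conditions: Ph3PCH3Br, KN(SiMe3)2, THF, 0 °C; then 7, 0 → 25 °C
Reagents that add atoms: methyltriphenylphosphonium bromide, C[P+](c1ccccc1)(c1ccccc1)c1ccccc1.[Br-]
Why: Wittig methylenation of the hydroxy-aldehyde form of the lactol should give the terminal alkene (target C5) and free only the hydroxyl on glucose C5, with the three carbinol stereocentres untouched.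

Step 5
Reactants: 9 5,7-O-benzylidene-1,2-dideoxy-4-O-(4-methoxybenzyl)-3-O-triisopropylsilyl-D-gluco-hept-1-enitol
Product: 10 5,7-O-benzylidene-1,2-dideoxy-4-O-(4-methoxybenzyl)-3-O-triisopropylsilyl-D-xylo-hept-1-en-6-ulose (a 2-phenyl-1,3-dioxan-5-one)
Conditions: Dess–Martin periodinane, CH2Cl2, 25 °C
Reagents that add atoms: none
Why: Dess–Martin oxidation of the only free secondary alcohol gives the dioxanone under near-neutral conditions that leave the alkene, PMB ether, acetal and silyl ether alone.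

Step 6
Reactants: 10 5,7-O-benzylidene-1,2-dideoxy-4-O-(4-methoxybenzyl)-3-O-triisopropylsilyl-D-xylo-hept-1-en-6-ulose; 8 methyltriphenylphosphonium bromide
Product: 11 5,7-O-benzylidene-1,2,6-trideoxy-6-methylene-4-O-(4-methoxybenzyl)-3-O-triisopropylsilyl-D-xylo-hept-1-enitol (1,6-diene)
Conditions: Ph3PCH3Br, KN(SiMe3)2, THF, −78 → 0 °C
Reagents that add atoms: methyltriphenylphosphonium bromide, C[P+](c1ccccc1)(c1ccccc1)c1ccccc1.[Br-]
Why: Wittig methylenation of the ketone gives the 1,1-disubstituted alkene whose carbon becomes C1; the α-stereocentre (target C2) is equatorial on the benzylidene dioxane, so enolisation should not invert it.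

Step 7
Reactants: 11 5,7-O-benzylidene-1,2,6-trideoxy-6-methylene-4-O-(4-methoxybenzyl)-3-O-triisopropylsilyl-D-xylo-hept-1-enitol
Product: 12 bicyclic cyclopentene C1=C5 (target numbering): O2,O7-benzylidene acetal (O2 β), C3 α-OPMB, C4 β-OTIPS
Conditions: second-generation Grubbs catalyst RuCl2(=CHPh)(PCy3)(H2IMes) (5 mol %), CH2Cl2 (dilute), 40 °C
Reagents that add atoms: none
Why: Ring-closing metathesis of the 1,6-diene closes the cyclopentene with loss of ethylene; five-ring closure onto a 1,1-disubstituted alkene is routine with this catalyst and sets no stereocentre.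

Step 8
Reactants: 12 bicyclic cyclopentene with O2,O7-benzylidene acetal, C3 α-OPMB, C4 β-OTIPS
Product: 13 bicyclic cyclopentene with O2,O7-benzylidene acetal, C3 α-OH, C4 β-OTIPS
Conditions: DDQ, CH2Cl2/pH 7 buffer, 0 → 25 °C
Reagents that add atoms: none
Why: Oxidative PMB cleavage by DDQ (benzylic hydride abstraction, hydrolysis of the oxocarbenium ion) frees O3 alone, since a plain benzylidene acetal and a silyl ether are stable to DDQ.

Step 9
Reactants: 13 bicyclic cyclopentene with C3 α-OH; 14 benzoyl chloride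
Product: 15 bicyclic cyclopentene with O2,O7-benzylidene acetal, C3 α-OBz, C4 β-OTIPS
Conditions: BzCl, pyridine, DMAP (cat.), CH2Cl2, 0 → 25 °C
Reagents that add atoms: benzoyl chloride, O=C(Cl)c1ccccc1
Why: DMAP-catalysed acylation of the only free hydroxyl installs the C3 benzoate of the target with retention (O3 α).

Step 10
Reactants: 15 bicyclic cyclopentene with O2,O7-benzylidene acetal, C3 α-OBz, C4 β-OTIPS
Product: 16 cyclopentene C1=C5 with C1–CH2OH, C2 β-OH, C3 α-OBz, C4 β-OTIPS
Conditions: camphorsulfonic acid (cat.), MeOH/CH2Cl2, 25 °C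
Reagents that add atoms: none
Why: Acid-catalysed transacetalisation with methanol removes the benzylidene acetal and frees O2 and O7, while the secondary TIPS ether and the benzoate tolerate catalytic sulfonic acid at room temperature.

Step 11
Reactants: 16 cyclopentene diol (C1–CH2OH, C2 β-OH); 17 tert-butyl(chloro)diphenylsilane
Product: 18 cyclopentene C1=C5 with C1–CH2OTBDPS, C2 β-OH, C3 α-OBz, C4 β-OTIPS
Conditions: TBDPSCl, imidazole, CH2Cl2, 0 °C
Reagents that add atoms: tert-butyl(chloro)diphenylsilane, CC(C)(C)[Si](Cl)(c1ccccc1)c1ccccc1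
Why: Silylation with the bulky chloride is selective for the primary allylic O7 over the hindered secondary O2.

Step 12
Reactants: 18 cyclopentene with C1–CH2OTBDPS, C2 β-OH, C3 α-OBz, C4 β-OTIPS; 19 di-tert-butyl dicarbonate
Product: 20 cyclopentene C1=C5 with C1–CH2OTBDPS, C2 β-OBoc, C3 α-OBz, C4 β-OTIPS
Conditions: Boc2O, DMAP (cat.), MeCN, 25 °C
Reagents that add atoms: di-tert-butyl dicarbonate, CC(C)(C)OC(=O)OC(=O)OC(C)(C)C
Why: DMAP-catalysed acylation of the last free hydroxyl installs the tert-butyl carbonate tether on O2; a trans-1,2 benzoate on a cyclopentane should not migrate under these conditions.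

Step 13
Reactants: 20 cyclopentene with C1–CH2OTBDPS, C2 β-OBoc, C3 α-OBz, C4 β-OTIPS; 21 phenyl(tribromomethyl)mercury
Product: 22 6,6-dibromobicyclo[3.1.0]hexane (cyclopropane on the α face) with C1–CH2OTBDPS, C2 β-OBoc, C3 α-OBz, C4 β-OTIPS
Conditions: PhHgCBr3 (excess), benzene, 80 °C
Reagents that add atoms: phenyl(tribromomethyl)mercury, BrC(Br)(Br)[Hg]c1ccccc1
Why: Thermal loss of PhHgBr transfers CBr2 to the alkene in a stereospecific [2+1] cycloaddition under neutral conditions that benzoate and carbonate survive; addition is expected anti to the β groups on C2 and C4 (new centres C1 and C5, cis-fused), although either face serves the next step.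

Step 14
Reactants: 22 6,6-dibromobicyclo[3.1.0]hexane with C1–CH2OTBDPS, C2 β-OBoc, C3 α-OBz, C4 β-OTIPS
Product: 25 6-bromocyclohex-5-ene with cis-fused 1β,2β-cyclic carbonate (C1 α-CH2OTBDPS; C3 α-OBz; C4 β-OTIPS), via 2-bromocyclohexenyl cation 23 (not isolated), via 2-tert-butoxy-1,3-dioxolan-2-ylium ion 24 (not isolated)
Conditions: AgBF4 (2.5 equiv), 2,6-di-tert-butyl-4-methylpyridine, ClCH2CH2Cl, 25 → 60 °C, dark
Reagents that add atoms: none
Why: AgBF4 removes the endo bromide while the C1–C5 bond opens in a disrotatory two-electron electrocyclic process, so that release of cyclopropane strain turns the five-membered ring into the six-membered 2-bromoallyl cation 23 (C1–C6–C5); this is the known silver-promoted ring expansion of ring-fused gem-dibromocyclopropanes with capture by a tethered carbonate or carbamate. The carbonyl oxygen of the C2 tert-butyl carbonate then adds to C1 in a 5-exo-trig closure to give ion 24, which loses isobutene and so makes the capture irreversible. The carbocycle is therefore formed by ring expansion without a new C–C bond, and the carbonate ring by 5-exo O–C1 closure. The only new stereocentre, C1, is fixed by the tether: the carbonate on β-O2 can only close cis, so O1 becomes β and C7 α from either cyclopropane diastereomer. The step needs capture at C1 rather than C5 and by the carbonate rather than another group; the tether cannot reach C5, O4 and O7 carry silyl ethers that cannot take part, and the C3 benzoate could reach the cation only from the α face through a slower, reversible bridged six-membered closure. The hindered pyridine takes up the HBF4 released so that the silyl ethers survive.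

Step 15
Reactants: 25 6-bromocyclohex-5-ene 1β,2β-cyclic carbonate
Product: 26 cyclohex-5-ene with cis-fused 1β,2β-cyclic carbonate, C1 α-CH2OTBDPS, C3 α-OBz, C4 β-OTIPS
Conditions: Bu3SnH, AIBN, toluene, 90 °C
Reagents that add atoms: none
Why: Radical chain reduction of the vinylic bromide (bromine abstraction by the stannyl radical, hydrogen transfer to the σ-vinyl radical) leaves the allylic carbonate, benzoate and silyl ethers untouched, which a palladium-catalysed reduction of an allylic carbonate would not guarantee.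

Step 16
Reactants: 26 cyclohex-5-ene cyclic carbonate with C1 α-CH2OTBDPS, C3 α-OBz, C4 β-OTIPS
Product: 27 cyclohex-5-ene with cis-fused 1β,2β-cyclic carbonate, C1 α-CH2OH, C3 α-OBz, C4 β-OH
Conditions: HF·pyridine, THF, 0 → 25 °C
Reagents that add atoms: none
Why: Fluoride desilylation under acidic, non-basic conditions removes both silyl ethers without migration of the benzoate or the carbonate.

Step 17
Reactants: 27 cyclohex-5-ene cyclic carbonate with C1 α-CH2OH, C3 α-OBz, C4 β-OH; 14 benzoyl chloride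
Product: 28 cyclohex-5-ene with cis-fused 1β,2β-cyclic carbonate, C1 α-CH2OBz, C3 α-OBz, C4 β-OH
Conditions: BzCl (1.1 equiv), 2,4,6-collidine, CH2Cl2, −78 → −40 °C
Reagents that add atoms: benzoyl chloride, O=C(Cl)c1ccccc1
Why: Kinetic acylation with an acid chloride and a hindered pyridine at low temperature is selective for the primary O7 over the secondary allylic O4, and the weak base does not move the carbonate.

Step 18
Reactants: 28 cyclohex-5-ene cyclic carbonate with C1 α-CH2OBz, C3 α-OBz, C4 β-OH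
Product: 29 1α-benzoyloxymethyl-3α-benzoyloxycyclohex-5-ene-1β,2β,4β-triol
Conditions: LiOH (1.05 equiv), THF/H2O, 0 °C; then aq. NH4Cl
Reagents that add atoms: none
Why: Hydroxide should open the strained five-membered cyclic carbonate faster than it attacks the benzoates, and the single equivalent is used up as hydrogencarbonate, so the esters should survive and no stereocentre is touched.

**Compound list**

1 | phenyl 4,6-O-[(R)-benzylidene]-1-thio-β-D-glucopyranoside | [C@@H]1(c2ccccc2)OC[C@H]3O[C@@H](Sc4ccccc4)[C@H](O)[C@@H](O)[C@@H]3O1 | starting material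
2 | 4-methoxybenzyl chloride | COc1ccc(CCl)cc1 | starting material
3 | 2,3-O-dibutylstannylene acetal of 1 | [C@@H]1(c2ccccc2)OC[C@H]3O[C@@H](Sc4ccccc4)[C@H](O[Sn](CCCC)(CCCC)O5)[C@@H]5[C@@H]3O1 | intermediate (not isolated)
4 | phenyl 4,6-O-benzylidene-3-O-(4-methoxybenzyl)-1-thio-β-D-glucopyranoside | [C@@H]1(c2ccccc2)OC[C@H]3O[C@@H](Sc4ccccc4)[C@H](O)[C@@H](OCc5ccc(OC)cc5)[C@@H]3O1 | intermediate
5 | triisopropylsilyl trifluoromethanesulfonate | CC(C)[Si](OS(=O)(=O)C(F)(F)F)(C(C)C)C(C)C | starting material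
6 | phenyl 4,6-O-benzylidene-3-O-(4-methoxybenzyl)-2-O-triisopropylsilyl-1-thio-β-D-glucopyranoside | [C@@H]1(c2ccccc2)OC[C@H]3O[C@@H](Sc4ccccc4)[C@H](O[Si](C(C)C)(C(C)C)C(C)C)[C@@H](OCc5ccc(OC)cc5)[C@@H]3O1 | intermediate
7 | 4,6-O-benzylidene-3-O-(4-methoxybenzyl)-2-O-triisopropylsilyl-D-glucopyranose (anomer mixture) | [C@@H]1(c2ccccc2)OC[C@H]3OC(O)[C@H](O[Si](C(C)C)(C(C)C)C(C)C)[C@@H](OCc4ccc(OC)cc4)[C@@H]3O1 | intermediate
8 | methyltriphenylphosphonium bromide | C[P+](c1ccccc1)(c1ccccc1)c1ccccc1.[Br-] | starting material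
9 | 5,7-O-benzylidene-1,2-dideoxy-4-O-(4-methoxybenzyl)-3-O-triisopropylsilyl-D-gluco-hept-1-enitol | [C@@H]1(c2ccccc2)OC[C@@H](O)[C@@H](O1)[C@H](OCc3ccc(OC)cc3)[C@@H](O[Si](C(C)C)(C(C)C)C(C)C)C=C | intermediate
10 | 5,7-O-benzylidene-1,2-dideoxy-4-O-(4-methoxybenzyl)-3-O-triisopropylsilyl-D-xylo-hept-1-en-6-ulose | [C@@H]1(c2ccccc2)OCC(=O)[C@@H](O1)[C@H](OCc3ccc(OC)cc3)[C@@H](O[Si](C(C)C)(C(C)C)C(C)C)C=C | intermediate
11 | 5,7-O-benzylidene-1,2,6-trideoxy-6-methylene-4-O-(4-methoxybenzyl)-3-O-triisopropylsilyl-D-xylo-hept-1-enitol | [C@@H]1(c2ccccc2)OCC(=C)[C@@H](O1)[C@H](OCc3ccc(OC)cc3)[C@@H](O[Si](C(C)C)(C(C)C)C(C)C)C=C | intermediate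
12 | bicyclic cyclopentene C1=C5: O2,O7-benzylidene acetal (O2 β), C3 α-OPMB, C4 β-OTIPS | [C@@H]1(c2ccccc2)OCC3=C[C@H](O[Si](C(C)C)(C(C)C)C(C)C)[C@@H](OCc4ccc(OC)cc4)[C@@H]3O1 | intermediate
13 | bicyclic cyclopentene C1=C5: O2,O7-benzylidene acetal, C3 α-OH, C4 β-OTIPS | [C@@H]1(c2ccccc2)OCC3=C[C@H](O[Si](C(C)C)(C(C)C)C(C)C)[C@@H](O)[C@@H]3O1 | intermediate
14 | benzoyl chloride | O=C(Cl)c1ccccc1 | starting material
15 | bicyclic cyclopentene C1=C5: O2,O7-benzylidene acetal, C3 α-OBz, C4 β-OTIPS | [C@@H]1(c2ccccc2)OCC3=C[C@H](O[Si](C(C)C)(C(C)C)C(C)C)[C@@H](OC(=O)c4ccccc4)[C@@H]3O1 | intermediate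
16 | cyclopentene C1=C5: C1–CH2OH, C2 β-OH, C3 α-OBz, C4 β-OTIPS | OCC1=C[C@H](O[Si](C(C)C)(C(C)C)C(C)C)[C@@H](OC(=O)c2ccccc2)[C@@H]1O | intermediate
17 | tert-butyl(chloro)diphenylsilane | CC(C)(C)[Si](Cl)(c1ccccc1)c1ccccc1 | starting material
18 | cyclopentene C1=C5: C1–CH2OTBDPS, C2 β-OH, C3 α-OBz, C4 β-OTIPS | CC(C)(C)[Si](c1ccccc1)(c1ccccc1)OCC1=C[C@H](O[Si](C(C)C)(C(C)C)C(C)C)[C@@H](OC(=O)c2ccccc2)[C@@H]1O | intermediate
19 | di-tert-butyl dicarbonate | CC(C)(C)OC(=O)OC(=O)OC(C)(C)C | starting material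
20 | cyclopentene C1=C5: C1–CH2OTBDPS, C2 β-OBoc, C3 α-OBz, C4 β-OTIPS | CC(C)(C)[Si](c1ccccc1)(c1ccccc1)OCC1=C[C@H](O[Si](C(C)C)(C(C)C)C(C)C)[C@@H](OC(=O)c2ccccc2)[C@@H]1OC(=O)OC(C)(C)C | intermediate
21 | phenyl(tribromomethyl)mercury | BrC(Br)(Br)[Hg]c1ccccc1 | starting material
22 | 6,6-dibromobicyclo[3.1.0]hexane (cyclopropane α): C1–CH2OTBDPS, C2 β-OBoc, C3 α-OBz, C4 β-OTIPS | CC(C)(C)[Si](c1ccccc1)(c1ccccc1)OC[C@]12[C@H]([C@H](O[Si](C(C)C)(C(C)C)C(C)C)[C@@H](OC(=O)c3ccccc3)[C@@H]1OC(=O)OC(C)(C)C)C2(Br)Br | intermediate (key-step precursor)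
23 | 2-bromocyclohexenyl (allyl) cation C1–C6–C5 as tetrafluoroborate, C2 β-OBoc, C3 α-OBz, C4 β-OTIPS, C1–CH2OTBDPS | CC(C)(C)[Si](c1ccccc1)(c1ccccc1)OC[C+]1C(Br)=C[C@H](O[Si](C(C)C)(C(C)C)C(C)C)[C@@H](OC(=O)c2ccccc2)[C@@H]1OC(=O)OC(C)(C)C.F[B-](F)(F)F | intermediate (not isolated)
24 | cis-fused 2-tert-butoxy-1,3-dioxolan-2-ylium ion on O1/O2 as tetrafluoroborate | CC(C)(C)[Si](c1ccccc1)(c1ccccc1)OC[C@@]1(O[C+](OC(C)(C)C)O2)C(Br)=C[C@H](O[Si](C(C)C)(C(C)C)C(C)C)[C@@H](OC(=O)c3ccccc3)[C@@H]12.F[B-](F)(F)F | intermediate (not isolated)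
25 | 6-bromocyclohex-5-ene: cis-fused 1β,2β-cyclic carbonate, C1 α-CH2OTBDPS, C3 α-OBz, C4 β-OTIPS | CC(C)(C)[Si](c1ccccc1)(c1ccccc1)OC[C@@]1(OC(=O)O2)C(Br)=C[C@H](O[Si](C(C)C)(C(C)C)C(C)C)[C@@H](OC(=O)c3ccccc3)[C@@H]12 | intermediate (key-step product)
26 | cyclohex-5-ene: 1β,2β-cyclic carbonate, C1 α-CH2OTBDPS, C3 α-OBz, C4 β-OTIPS | CC(C)(C)[Si](c1ccccc1)(c1ccccc1)OC[C@@]1(OC(=O)O2)C=C[C@H](O[Si](C(C)C)(C(C)C)C(C)C)[C@@H](OC(=O)c3ccccc3)[C@@H]12 | intermediate
27 | cyclohex-5-ene: 1β,2β-cyclic carbonate, C1 α-CH2OH, C3 α-OBz, C4 β-OH | OC[C@@]1(OC(=O)O2)C=C[C@H](O)[C@@H](OC(=O)c3ccccc3)[C@@H]12 | intermediate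
28 | cyclohex-5-ene: 1β,2β-cyclic carbonate, C1 α-CH2OBz, C3 α-OBz, C4 β-OH | O=C(OC[C@@]1(OC(=O)O2)C=C[C@H](O)[C@@H](OC(=O)c3ccccc3)[C@@H]12)c1ccccc1 | intermediate
29 | 1α-benzoyloxymethyl-3α-benzoyloxycyclohex-5-ene-1β,2β,4β-triol | O=C(OC[C@@]1(O)C=C[C@H](O)[C@@H](OC(=O)c2ccccc2)[C@@H]1O)c1ccccc1 | target

**Step count and risks**

Total: 18 steps. Longest linear sequence: 18 steps (from 1).

Steps most likely to fail:

1. Step 14 (key step). Ionisation may be slow because three oxygen-bearing carbons flank the developing allyl cation, and the cation may be diverted by capture through the C3 benzoate or adventitious water, by proton loss to a diene, or by acid-induced desilylation. The fallback builds the six-membered ring without a cation and sets out from ketone 10. Vinylmagnesium bromide (THF, −78 °C) should add equatorially, trans to the side chain on the dioxanone, to give the tertiary allylic alcohol F1 with O1 already cis to O2. Ring-closing metathesis of this 1,7-diene with the second-generation Grubbs catalyst would give the trans-fused cyclohexene F2. DDQ would free O3 to give the cyclohexenediol F3, and benzoyl chloride/pyridine/DMAP would acylate only this secondary hydroxyl to give the benzoate F4. Camphorsulfonic acid in methanol would remove the benzylidene acetal to give the triol F5, and benzoyl chloride/2,4,6-collidine at low temperature would acylate the primary O7 to give the dibenzoate F6. HF·pyridine would then remove the silyl ether, and the sequence returns to the route at the target 29.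

2. Step 13. Carbene transfer to a hindered alkene flanked by two electron-withdrawing allylic oxygens may be too slow, and the heated product may ring-open prematurely. The fallback makes the cyclopropane earlier on the more electron-rich, base-stable alkene and sets out from 12. CHBr3 with 50% aqueous NaOH and benzyltriethylammonium chloride (phase-transfer generation of CBr2) should give the dibromocyclopropane acetal F7, expected on the α face. The operations of steps 8–12 then follow in the same order: DDQ to the alcohol F8, benzoyl chloride/pyridine/DMAP to the benzoate F9, camphorsulfonic acid/MeOH to the diol F10, TBDPSCl/imidazole to the primary silyl ether F11, and Boc2O/DMAP, which rejoins the route at 22.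

3. Step 18. Hydroxide may also cleave the benzoates, or the alkoxides formed may move the C3 benzoate to O2 or O4. The fallback makes the last deprotection acidic and sets out from 26. K2CO3 in methanol would remove carbonate and benzoate alike to give the triol F12. 2,2-Dimethoxypropane with pyridinium p-toluenesulfonate would close an acetonide on the cis-diol O1/O2 to give the acetonide F13, and benzoyl chloride/DMAP would re-benzoylate the only free hydroxyl, O3, to give the benzoate F14. HF·pyridine buffered with pyridine would remove both silyl groups to give the diol F15, and benzoyl chloride/2,4,6-collidine would acylate the primary O7 to give the dibenzoate acetonide F16. Aqueous acetic acid would then remove the acetonide and return to the route at 29.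

**Further compounds**

F1 | step 14 | tertiary allylic alcohol from vinyl addition to 10 (O1 cis to O2) | [C@@H]1(c2ccccc2)OC[C@@](O)(C=C)[C@@H](O1)[C@H](OCc3ccc(OC)cc3)[C@@H](O[Si](C(C)C)(C(C)C)C(C)C)C=C
F2 | step 14 | cyclohex-5-ene with O2,O7-benzylidene acetal, C1 β-OH, C3 α-OPMB, C4 β-OTIPS | [C@@H]1(c2ccccc2)OC[C@@]3(O)C=C[C@H](O[Si](C(C)C)(C(C)C)C(C)C)[C@@H](OCc4ccc(OC)cc4)[C@@H]3O1
F3 | step 14 | cyclohex-5-ene with O2,O7-benzylidene acetal, C1 β-OH, C3 α-OH, C4 β-OTIPS | [C@@H]1(c2ccccc2)OC[C@@]3(O)C=C[C@H](O[Si](C(C)C)(C(C)C)C(C)C)[C@@H](O)[C@@H]3O1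
F4 | step 14 | cyclohex-5-ene with O2,O7-benzylidene acetal, C1 β-OH, C3 α-OBz, C4 β-OTIPS | [C@@H]1(c2ccccc2)OC[C@@]3(O)C=C[C@H](O[Si](C(C)C)(C(C)C)C(C)C)[C@@H](OC(=O)c4ccccc4)[C@@H]3O1
F5 | step 14 | cyclohex-5-ene with C1 α-CH2OH, C1 β-OH, C2 β-OH, C3 α-OBz, C4 β-OTIPS | OC[C@@]1(O)C=C[C@H](O[Si](C(C)C)(C(C)C)C(C)C)[C@@H](OC(=O)c2ccccc2)[C@@H]1O
F6 | step 14 | 4-O-triisopropylsilyl ether of the target | O=C(OC[C@@]1(O)C=C[C@H](O[Si](C(C)C)(C(C)C)C(C)C)[C@@H](OC(=O)c2ccccc2)[C@@H]1O)c1ccccc1
F7 | step 13 | 6,6-dibromobicyclo[3.1.0]hexane (cyclopropane α) with O2,O7-benzylidene acetal, C3 α-OPMB, C4 β-OTIPS | [C@@H]3(c4ccccc4)OC[C@]12[C@H]([C@H](O[Si](C(C)C)(C(C)C)C(C)C)[C@@H](OCc5ccc(OC)cc5)[C@@H]1O3)C2(Br)Br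
F8 | step 13 | 6,6-dibromobicyclo[3.1.0]hexane with O2,O7-benzylidene acetal, C3 α-OH, C4 β-OTIPS | [C@@H]3(c4ccccc4)OC[C@]12[C@H]([C@H](O[Si](C(C)C)(C(C)C)C(C)C)[C@@H](O)[C@@H]1O3)C2(Br)Br
F9 | step 13 | 6,6-dibromobicyclo[3.1.0]hexane with O2,O7-benzylidene acetal, C3 α-OBz, C4 β-OTIPS | [C@@H]3(c4ccccc4)OC[C@]12[C@H]([C@H](O[Si](C(C)C)(C(C)C)C(C)C)[C@@H](OC(=O)c5ccccc5)[C@@H]1O3)C2(Br)Br
F10 | step 13 | 6,6-dibromobicyclo[3.1.0]hexane with C1–CH2OH, C2 β-OH, C3 α-OBz, C4 β-OTIPS | OC[C@]12[C@H]([C@H](O[Si](C(C)C)(C(C)C)C(C)C)[C@@H](OC(=O)c3ccccc3)[C@@H]1O)C2(Br)Br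
F11 | step 13 | 6,6-dibromobicyclo[3.1.0]hexane with C1–CH2OTBDPS, C2 β-OH, C3 α-OBz, C4 β-OTIPS | CC(C)(C)[Si](c1ccccc1)(c1ccccc1)OC[C@]12[C@H]([C@H](O[Si](C(C)C)(C(C)C)C(C)C)[C@@H](OC(=O)c3ccccc3)[C@@H]1O)C2(Br)Br
F12 | step 18 | cyclohex-5-ene-1β,2β,3α-triol with C1 α-CH2OTBDPS, C4 β-OTIPS | CC(C)(C)[Si](c1ccccc1)(c1ccccc1)OC[C@@]1(O)C=C[C@H](O[Si](C(C)C)(C(C)C)C(C)C)[C@@H](O)[C@@H]1O
F13 | step 18 | 1,2-O-isopropylidene acetal of F12 (C3 α-OH free) | CC(C)(C)[Si](c1ccccc1)(c1ccccc1)OC[C@@]1(OC(C)(C)O2)C=C[C@H](O[Si](C(C)C)(C(C)C)C(C)C)[C@@H](O)[C@@H]12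
F14 | step 18 | 3-O-benzoate of F13 | CC(C)(C)[Si](c1ccccc1)(c1ccccc1)OC[C@@]1(OC(C)(C)O2)C=C[C@H](O[Si](C(C)C)(C(C)C)C(C)C)[C@@H](OC(=O)c3ccccc3)[C@@H]12
F15 | step 18 | 1,2-O-isopropylidene cyclohex-5-ene with C1 α-CH2OH, C3 α-OBz, C4 β-OH | OC[C@@]1(OC(C)(C)O2)C=C[C@H](O)[C@@H](OC(=O)c3ccccc3)[C@@H]12
F16 | step 18 | 1,2-O-isopropylidene acetal of the target | O=C(OC[C@@]1(OC(C)(C)O2)C=C[C@H](O)[C@@H](OC(=O)c3ccccc3)[C@@H]12)c1ccccc1
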